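The readings are calculated for an exercise; the scatter is artificial.

At early times we read the flask through g, the fraction of G left, and ln(1/g), which grows in step with time for any first-order decay.

the same everywhere: G 48 mM; X 2.4 mM
- Sunday's: J 96 mM; the very flask that is asked about, followed so far
- Monday's: J 64 mM; run made earlier
- flask: J 96.0 mM

| run | time / min | L / % | G / % |
|---|---|---|---|
| Sunday's | 4.00 | 6.0 | 92.9 |
| Sunday's | 6.00 | 12.2 | 86.1 |
| Sunday's | 12.0 | 40.9 | 57.2 |
| Sunday's | 25.0 | 95.4 | 4.0 |
| Sunday's | 50.0 | 99.4 | 0.1 |
| Monday's | 3.00 | 3.3 | 96.0 |
| Monday's | 10.0 | 31.0 | 66.4 |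
| Monday's | 15.0 | 58.3 | 39.7 |
| Monday's | 25.0 | 96.3 | 2.9 |
| Monday's | 40.0 | 99.6 | 0 |

(each reading ± 0.3 percentage points)

* factor on the rate of making L when 10% of the G are converted if J is charged twice over
* factor on the rate when 10% of the G are converted if X is charged at 25 mM instead

- the numbers in the tables scatter with a standard deviation of 0.3 percentage points
- steps under discussion: J + Z <-> D; X -> Z; E -> Z + L; D -> Z + Q; G + Z <-> E
- what is bound to the catalyst counts as converted
- no earlier run changes the charge of X; that part of a forecast is a guess

Two extreme flasks can be solved in the head. In the first, all the catalyst works from the start, so ln(1/g) grows with t, and the rate at a given g scales with the charge of X, giving a factor of 10.4 for the new charge. In the second, working catalyst Z appears from X at a steady pace, a ramp (an induction period), so ln(1/g) grows as the square of t. Sunday's reading at 6.00 min gives 15.5 min for T, the ramp time, which is the time divided by the root of ln(1/g).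

On a ramp, the rate at a given g goes as 1/T. If the ramp's slope follows the charge of X, which is a guess because no run varies X, the factor is the root of the charge ratio, 3.23. While Sunday's time doubles from 6.00 min to 12.0 min, ln(1/g) grows by a factor of 3.73. The first extreme gives 2 there and the ramp 4, so this reading puts Sunday's flask nearer the ramp. Monday's T, with less J, reads 15.6 min, nearly Sunday's. We therefore commit to about 1 for doubling J, though the two runs span a smaller step in J, and about 3.23 for X. The forecast says 0.96 and 3.1, calling the latter “a square-root effect”.

The simulation gives 0.966 and 2.96, the second far below the full-catalyst factor, from these steps: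

    J + Z ⇌ D (K = 5.70 M⁻¹, k = 0.630 M⁻¹ s⁻¹)
    X → Z (k = 0.00150 s⁻¹)
    E → Z + L (k = 0.0390 s⁻¹)
    D → Z + Q (k = 0.0350 s⁻¹)
    G + Z ⇌ E (K = 440 M⁻¹, k = 6.20 M⁻¹ s⁻¹)

In Sunday's flask, 10% of the G is converted at 4.94 min, and T puts that point at 5.03 min. For a second flask, Sunday's with X charged twice over, the ramp reckoning divides T by the root of that charge ratio, which puts the factor on that time at 0.707, and the run gives 0.671.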